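The eudesmane core is cut across ring A at C1–C10 and C4–C5, which turns ring B into thymoquinone (methyl on C10, isopropyl on C7, oxygen on C6) and ring A into (E)-penta-1,3-diene. A single enantioselective, oxazaborolidinium-catalysed Diels–Alder reaction on the methyl-bearing C5=C10 alkene, activated through the C6 carbonyl, closes ring A and fixes the C10 quaternary centre that controls everything later. Both partners are commercial, so no precursor synthesis is needed. Afterwards the C7=C8 alkene and C9 oxygen are removed, C5 is epimerised to the trans fusion, and the 6β-hydroxyl, made by α-face reduction, steers oxygen onto the β face of C4 before the isoferuloyl ester is attached.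

Key step: step 1

Remark on numbering: eudesmane numbering is used; ring A = C1–C5 and C10, ring B = C5–C10, C14 = CH3 on C10, C15 = CH3 on C4, C11–C13 = isopropyl on C7; β is the face of the C10 methyl.

Assumption: the catalyst antipode is chosen from the usual binding model (boron on the carbonyl lone pair next to the α-C–H, aryl group on the carbinol carbon shielding the rear face), which puts the diene on the α face of C5=C10 for the catalyst from (R)-α,α-diphenylprolinol, precursor SMILES Cc1ccccc1B1OC(c2ccccc2)(c2ccccc2)[C@H]2CCCN12; should the sense prove opposite, the (S)-derived antipode is used with no other change.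

Step 1
Reactants: 1 thymoquinone (2-isopropyl-5-methyl-1,4-benzoquinone); 2 (E)-penta-1,3-diene
Product: 3 cis-fused 5β-H-eudesma-2,7-diene-6,9-dione (4α-CH3/4β-H, 10β-CH3)
Conditions: (R)-diphenylprolinol-derived B-(o-tolyl)oxazaborolidine (20 mol%) + Tf2NH (18 mol%), 2 (5 equiv), CH2Cl2, −78 → −40 °C
Reagents that add atoms: none
Why: Triflimide protonates the oxazaborolidine nitrogen, and the resulting cationic boron binds the C6 carbonyl at the lone pair next to C5–H (the lone pair of O9 that would activate the same alkene is flanked by the C10 methyl), which makes C10 the electrophilic end of C5=C10. The diene then adds in a concerted, asynchronous endo [4+2] cycloaddition, its unsubstituted terminus C1 bonding to C10 and C4 to C5; the closest known reaction type is the oxazaborolidinium-catalysed Diels–Alder reaction of 2,5-dialkyl-1,4-benzoquinones. Ring A closes as a cyclohexene by this suprafacial six-electron cycloaddition. C10 (methyl β) and C5 (hydrogen β, cis fusion) are set by the catalyst, whose aryl group shields the β face of the bound quinone so that the diene approaches from the α face, and C4 (methyl α, hydrogen β) is set by the endo orientation of the (E)-diene. The step needs site selectivity for C5=C10 over C7=C8 and the stated orientation; the first is secured because reaction at C7=C8 would build a quaternary centre carrying isopropyl, the second by the single accessible coordination site on O6. Of the three new centres only C10 must last: C5 is corrected in step 3 and C4 is reset in steps 7 to 9.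

Step 2
Reactants: 3 cis-fused 5β-H-eudesma-2,7-diene-6,9-dione
Product: 4 cis-fused 5β-H-eudesm-2-ene-6,9-dione (mixture of C7 epimers)
Conditions: Zn dust, AcOH, rt
Reagents that add atoms: none
Why: Dissolving-metal reduction of the ene-dione (Zn/AcOH) is the standard chemoselective way to saturate the C7=C8 bond of quinone Diels–Alder adducts and leaves the isolated C2=C3 alkene untouched; the C7 epimers converge in step 3.

Step 3
Reactants: 4 cis-fused 5β-H-eudesm-2-ene-6,9-dione
Product: 5 trans-fused 5α-H-eudesm-2-ene-6,9-dione (4β-H, 7β-isopropyl, 10β-CH3)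
Conditions: NaOMe (0.3 equiv), MeOH, rt, argon
Reagents that add atoms: none
Why: Thermodynamic enolate equilibration at C5 and C7, both α to the C6 ketone, should favour the trans-fused chair–chair dione with equatorial 7β-isopropyl, in which the axial C10 methyl keeps only two syn-axial hydrogens; recovered cis material is resubmitted.

Step 4
Reactants: 5 trans-fused 5α-H-eudesm-2-ene-6,9-dione
Product: 6 eudesm-2-ene-6β,9β-diol (4β-H, 5α-H, 7β-isopropyl)
Conditions: LiAlH4, THF, −78 → 0 °C
Reagents that add atoms: none
Why: Hydride reduction of both ketones, in which the β face of C6 is blocked by the syn-axial C10 methyl so that hydride enters from the α face and gives the axial 6β-alcohol, while C9 should give the equatorial 9β-alcohol by axial attack (its configuration is immaterial because the oxygen is removed in step 6).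

Step 5
Reactants: 6 eudesm-2-ene-6β,9β-diol
Product: 7 9β-O-(imidazol-1-ylthiocarbonyl)eudesm-2-en-6β-ol
Conditions: 1,1'-thiocarbonyldiimidazole (1.3 equiv), DMAP (cat.), ClCH2CH2Cl, 60 °C
Reagents that add atoms: 1,1'-thiocarbonyldiimidazole, S=C(n1ccnc1)n1ccnc1
Why: Site-selective O-thioacylation, since the equatorial C9 hydroxyl is far more accessible than the axial 6β-hydroxyl, which is syn-axial to the C10 methyl and flanked by C5 and the isopropyl-bearing C7.

Step 6
Reactants: 7 9β-O-(imidazol-1-ylthiocarbonyl)eudesm-2-en-6β-ol
Product: 8 eudesm-2-en-6β-ol (4β-H, 5α-H, 7β-isopropyl)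
Conditions: Bu3SnH, AIBN (cat.), toluene, 110 °C
Reagents that add atoms: none
Why: Barton–McCombie radical deoxygenation, in which the secondary C9 radical is quenched by the stannane faster than it could add 5-endo to C2=C3 and the free hydroxyl is inert.

Step 7
Reactants: 8 eudesm-2-en-6β-ol
Product: 9 eudesm-3-en-6β-ol (5α-H, 7β-isopropyl)
Conditions: RhCl3·3H2O (10 mol%), EtOH, 80 °C
Reagents that add atoms: none
Why: Metal-hydride alkene isomerisation by reversible syn hydrometalation and β-hydride elimination moves the cis-disubstituted C2=C3 alkene to the thermodynamically preferred trisubstituted C3=C4 position by loss of the axial H4β, while onward migration to C4=C5 would need a tertiary alkyl–rhodium at C4 and should be slow.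

Step 8
Reactants: 9 eudesm-3-en-6β-ol
Product: 10 3β,4β-epoxyeudesman-6β-ol
Conditions: VO(acac)2 (5 mol%), t-BuOOH, CH2Cl2, 0 °C → rt
Reagents that add atoms: tert-butyl hydroperoxide, CC(C)(C)OO
Why: Hydroxyl-directed vanadium-catalysed epoxidation of a homoallylic alcohol, in which the 6β-alkoxide, 1,3-diaxial to C4, binds vanadium and delivers the peroxide oxygen to the β face of C3=C4, overriding the steric preference for α attack and setting the C4–O bond β.

Step 9
Reactants: 10 3β,4β-epoxyeudesman-6β-ol
Product: 11 eudesmane-4β,6β-diol (4α-CH3, 5α-H, 7β-isopropyl, 10β-CH3)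
Conditions: LiAlH4, THF, reflux
Reagents that add atoms: none
Why: Reductive epoxide opening by SN2 hydride attack at the less substituted C3 from the α face (trans-diaxial opening) leaves the oxygen on C4 as the axial 4β tertiary alcohol with the C15 methyl α.

Step 10
Reactants: 12 isoferulic acid
Product: 14 (E)-3-[3-(tert-butyldimethylsilyloxy)-4-methoxyphenyl]prop-2-enoic acid, via bis-silylated isoferulate 13 (not isolated)
Conditions: TBSCl (2.5 equiv), imidazole, DMF, rt; then AcOH–THF–H2O, rt
Reagents that add atoms: tert-butyldimethylsilyl chloride, CC(C)(C)[Si](C)(C)Cl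
Why: Exhaustive silylation followed by selective hydrolysis of the labile silyl ester leaves the phenol masked as an aryl silyl ether so that it cannot act as a competing nucleophile in step 11.

Step 11
Reactants: 11 eudesmane-4β,6β-diol; 14 (E)-3-[3-(tert-butyldimethylsilyloxy)-4-methoxyphenyl]prop-2-enoic acid
Product: 16 4β-hydroxyeudesman-6β-yl (E)-3-[3-(tert-butyldimethylsilyloxy)-4-methoxyphenyl]prop-2-enoate, via mixed anhydride 15 (not isolated)
Conditions: 14 (2 equiv), 2,4,6-Cl3C6H2COCl, Et3N, THF, rt; then 11, DMAP (3 equiv), toluene, 80 °C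
Reagents that add atoms: none
Why: Yamaguchi esterification, in which DMAP-mediated acyl transfer from the mixed anhydride acylates the secondary 6β-hydroxyl (hindered, hence heat and excess acylating agent) while the tertiary 4β-hydroxyl does not react and the (E)-alkene is untouched.

Step 12
Reactants: 16 4β-hydroxyeudesman-6β-yl (E)-3-[3-(tert-butyldimethylsilyloxy)-4-methoxyphenyl]prop-2-enoate
Product: 17 4β-hydroxyeudesman-6β-yl isoferulate (CNP0291757.1)
Conditions: Bu4NF, AcOH, THF, 0 °C
Reagents that add atoms: none
Why: Fluoride-induced cleavage of the aryl silyl ether, buffered with acetic acid so that the phenoxide cannot attack the ester, releases the free phenol without touching the hindered ester or the tertiary alcohol.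

Compound list
1 | thymoquinone | CC1=CC(=O)C(C(C)C)=CC1=O | starting material
2 | (E)-penta-1,3-diene | C=C/C=C/C | starting material
3 | cis-fused 5β-H-eudesma-2,7-diene-6,9-dione (4β-H, 10β-CH3) | O=C1[C@H]2[C@](C)(CC=C[C@H]2C)C(=O)C=C1C(C)C | intermediate
4 | cis-fused 5β-H-eudesm-2-ene-6,9-dione, C7 epimer mixture | O=C1[C@H]2[C@](C)(CC=C[C@H]2C)C(=O)CC1C(C)C | intermediate
5 | trans-fused 5α-H-eudesm-2-ene-6,9-dione (7β-isopropyl) | O=C1[C@@H]2[C@](C)(CC=C[C@H]2C)C(=O)C[C@H]1C(C)C | intermediate
6 | eudesm-2-ene-6β,9β-diol | O[C@H]1[C@@H]2[C@](C)(CC=C[C@H]2C)[C@@H](O)C[C@H]1C(C)C | intermediate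
7 | 9β-O-(imidazol-1-ylthiocarbonyl)eudesm-2-en-6β-ol | O[C@H]1[C@@H]2[C@](C)(CC=C[C@H]2C)[C@@H](OC(=S)n3ccnc3)C[C@H]1C(C)C | intermediate
8 | eudesm-2-en-6β-ol | O[C@H]1[C@@H]2[C@](C)(CC=C[C@H]2C)CC[C@H]1C(C)C | intermediate
9 | eudesm-3-en-6β-ol | O[C@H]1[C@@H]2[C@](C)(CCC=C2C)CC[C@H]1C(C)C | intermediate
10 | 3β,4β-epoxyeudesman-6β-ol | O[C@H]1[C@@H]2[C@](C)(CC[C@@H]3O[C@]23C)CC[C@H]1C(C)C | intermediate
11 | eudesmane-4β,6β-diol | O[C@H]1[C@@H]2[C@](C)(CCC[C@]2(C)O)CC[C@H]1C(C)C | intermediate
12 | isoferulic acid | COc1ccc(/C=C/C(=O)O)cc1O | starting material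
13 | tert-butyldimethylsilyl (E)-3-[3-(tert-butyldimethylsilyloxy)-4-methoxyphenyl]prop-2-enoate | COc1ccc(/C=C/C(=O)O[Si](C)(C)C(C)(C)C)cc1O[Si](C)(C)C(C)(C)C | intermediate
14 | (E)-3-[3-(tert-butyldimethylsilyloxy)-4-methoxyphenyl]prop-2-enoic acid | COc1ccc(/C=C/C(=O)O)cc1O[Si](C)(C)C(C)(C)C | intermediate
15 | mixed anhydride of 14 with 2,4,6-trichlorobenzoic acid | COc1ccc(/C=C/C(=O)OC(=O)c2c(Cl)cc(Cl)cc2Cl)cc1O[Si](C)(C)C(C)(C)C | intermediate
16 | 4β-hydroxyeudesman-6β-yl (E)-3-[3-(tert-butyldimethylsilyloxy)-4-methoxyphenyl]prop-2-enoate | COc1ccc(/C=C/C(=O)O[C@H]2[C@@H]3[C@](C)(CCC[C@]3(C)O)CC[C@H]2C(C)C)cc1O[Si](C)(C)C(C)(C)C | intermediate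
17 | 4β-hydroxyeudesman-6β-yl isoferulate (CNP0291757.1) | COc1ccc(/C=C/C(=O)O[C@H]2[C@@H]3[C@](C)(CCC[C@]3(C)O)CC[C@H]2C(C)C)cc1O | target

Total step count: 12. Longest linear sequence: 11 steps (steps 1–9, 11, 12).

Steps most likely to fail

Step 1. The weakly nucleophilic diene may turn over too slowly at the temperatures needed for good facial discrimination, so that the adduct forms with eroded enantiomeric purity, or some addition may occur at C7=C8. The fallback sets out from 1 and 2: an achiral Lewis acid (BF3·OEt2, CH2Cl2, −40 °C) should give the racemic cis adduct F1 with the same site selectivity and orientation, and preparative chromatography on a chiral stationary phase separates the enantiomers and returns to the route at 3.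

Step 7. The hydride must add to the more hindered β face to reach H4β, so migration may stall at a C1=C2/C2=C3 mixture or run on towards C4=C5. The fallback sets out from 8 and moves the alkene stepwise. mCPBA (CH2Cl2, NaHCO3) should epoxidise the α face, away from the C10 methyl, to give 2α,3α-epoxyeudesman-6β-ol F2. LiAlH4 should open it trans-diaxially at C2 to give eudesmane-3α,6β-diol F3. The accessible 3α-hydroxyl is then mesylated in preference to the hindered 6β-hydroxyl (MsCl, pyridine, 0 °C) to give the 3α-mesylate F4. Base-induced anti elimination (KOtBu, DMSO) of this axial mesylate, to which H4β is antiperiplanar, should give mainly the more substituted alkene and returns to the route at 9; co-formed 8 is recycled.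

Step 8. Undirected epoxidation from the open α face may compete with delivery from the crowded 6β-hydroxyl, giving poor facial selectivity, or oxygen transfer may be slow. The fallback sets out from 9 and fixes the face through a tether. The lithium alkoxide (n-BuLi, THF, −78 °C) is trapped with Boc2O to give the 6β-tert-butyl carbonate F5. IBr (toluene, −80 °C) should add iodine to the α face while the carbonate oxygen closes onto C4 from the β face, giving the 3α-iodo-4β,6β-cyclic carbonate F6. Bu3SnH/AIBN removes the iodine to give the 4β,6β-cyclic carbonate F7, and K2CO3 in MeOH cleaves the carbonate, returning to the route at 11 and bypassing 10.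

Further compounds
F1 | step 1 | racemic cis-fused eudesma-2,7-diene-6,9-dione (3 and its enantiomer) | O=C1[C@H]2[C@](C)(CC=C[C@H]2C)C(=O)C=C1C(C)C.O=C1[C@@H]2[C@@](C)(CC=C[C@@H]2C)C(=O)C=C1C(C)C
F2 | step 7 | 2α,3α-epoxyeudesman-6β-ol | O[C@H]1[C@@H]2[C@](C)(C[C@H]3O[C@H]3[C@H]2C)CC[C@H]1C(C)C
F3 | step 7 | eudesmane-3α,6β-diol | O[C@H]1[C@@H]2[C@](C)(CC[C@@H](O)[C@H]2C)CC[C@H]1C(C)C
F4 | step 7 | 3α-methanesulfonyloxyeudesman-6β-ol | O[C@H]1[C@@H]2[C@](C)(CC[C@@H](OS(C)(=O)=O)[C@H]2C)CC[C@H]1C(C)C
F5 | step 8 | tert-butyl eudesm-3-en-6β-yl carbonate | CC(C)(C)OC(=O)O[C@H]1[C@@H]2[C@](C)(CCC=C2C)CC[C@H]1C(C)C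
F6 | step 8 | 3α-iodoeudesmane-4β,6β-diyl carbonate | O=C1O[C@H]2[C@@H]3[C@](C)(CC[C@@H](I)[C@]3(C)O1)CC[C@H]2C(C)C
F7 | step 8 | eudesmane-4β,6β-diyl carbonate | O=C1O[C@H]2[C@@H]3[C@](C)(CCC[C@]3(C)O1)CC[C@H]2C(C)C
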